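Reagent is the short charge in this flask, 0.400 M against 0.80 M of substrate, so it is the limiting reagent.

| setting | teal | amber | green | flask |
|---|---|---|---|---|
| substrate | 0.80 M | 0.80 M | 0.40 M | 0.80 M |
| reagent | 0.27 M | 0.60 M | 0.40 M | 0.400 M |
| remark | run made earlier | run made earlier | run made earlier |  |
| time |  |  |  | 4.0 min |

| run | time / min | other mono adduct / % | mono adduct / % |
|---|---|---|---|
| teal | 0.333 | 4.2 | 4.5 |
| teal | 0.500 | 5.8 | 5.1 |
| teal | 0.833 | 8.9 | 4.4 |
| teal | 1.33 | 12.0 | 3.1 |
| teal | 2.50 | 17.6 | 1.9 |
| teal | 4.00 | 24.0 | 1.7 |
| amber | 0.667 | 15.9 | 7.8 |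
| amber | 1.33 | 25.3 | 3.6 |
| amber | 2.00 | 33.1 | 4.2 |
| amber | 2.50 | 37.8 | 2.6 |
| amber | 3.00 | 40.8 | 4.1 |
| amber | 4.00 | 47.0 | 1.6 |
| green | 0.333 | 6.4 | 5.1 |
| green | 0.667 | 12.0 | 3.8 |
| green | 1.00 | 17.4 | 4.3 |
| green | 2.00 | 28.1 | 5.0 |
| green | 4.00 | 41.0 | 0.6 |

(readings scatter by 1 percentage point)

- what was read earlier has a scatter of 1 percentage point, one standard deviation
- reactions considered so far: reagent + other mono adduct -> double product; substrate + reagent <-> mono adduct; reagent + mono adduct -> double product; substrate + reagent -> other mono adduct

1. equivalents of reagent to substrate, everything else as given, that leave most other mono adduct at 4.0 min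
2. the amount of other mono adduct then, in percent of the substrate charged
3. the amount of other mono adduct with the amounts as given

We write the rate of making other mono adduct as k·c(substrate)·c(reagent). The amber run reads 47.0% of it at 4.00 min, which is 0.376 M made. Mono adduct reads 1.6% there, so we set it aside. Integrating the rate with both charges falling together gives k = 0.438 L mol⁻¹ min⁻¹, a reading that we carry as our apparent rate constant.

In the flask the start rate is then 0.140 M min⁻¹. Held for 4.0 min, that rate makes 70.0% of the substrate charged, but the reagent charge covers 50.0%, so the rate has to slow. Integrated, our reckoning gives 2.02 as the growth term and 0.268 M made, or 33.5%. By the end the reagent has cut the rate by a factor 0.330 and the substrate by 0.665. Together that is 0.219, and the mean rate is about half of the start rate. This reckoning holds no loss step, so we take no optimum from it.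

The forecast gave 34% for the flask and 60% at 1.7 equiv, an optimum it called “flat and poorly defined”. The flask gives 33.8%, and the best charge is 2.62 equiv, with 78.9%.

    reagent + other mono adduct → double product (k = 6.00 × 10⁻⁴ L mol⁻¹ s⁻¹)
    substrate + reagent ⇌ mono adduct (K = 0.180 L mol⁻¹, k = 0.0150 L mol⁻¹ s⁻¹)
    reagent + mono adduct → double product (k = 1.80 × 10⁻⁴ L mol⁻¹ s⁻¹)
    substrate + reagent → other mono adduct (k = 0.00900 L mol⁻¹ s⁻¹)

The neighbour flask takes 0.68 M of reagent, with the substrate charge and the time held. With the same k its start rate is 0.238 M min⁻¹. The same integration gives 1.23 as the growth term and 0.414 M made, or 51.7%. The end factors are then 0.391 for reagent and 0.482 for substrate, so the reagent factor stays the lower of the two. The neighbour flask gives 51.1% of other mono adduct, with 45.3% of substrate at the end.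

The numbers in the tables come from a simulation from invented constants, and the scatter is random.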